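The cyclohexene ring is read as a masked β-hydroxy ketone: the alkynyl-bearing sp2 carbon (C1) is a latent ketone and the acetoxy carbon (C3) its β-carbinol, so the bond from the vinylic CH (C2) to C3 is an aldol bond, while C3–C6 with their four oxygens map onto C1–C4 of D-galactose. A Ferrier carbocyclization converts a 6-deoxyhex-5-enopyranoside, an oxygen heterocycle of either anomeric configuration, into the carbocyclic ketol in one operation, forming C2–C3 and setting C3 under substrate control. Enol triflation and Sonogashira coupling with a separately built enyne then create the C1=C2 bond and attach the side chain.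

Key step: step 4

Ring numbering used throughout for the carbocycle: C1 = alkynyl-bearing sp2 carbon (ketone carbon in the early intermediates), C2 = vinylic CH, C3 = acetoxy carbon, C4 = methoxy carbon, C5 and C6 = the two hydroxyl carbons (C6 next to C1). CIP descriptors of carbocycles 7–19 refer to this numbering.
Assumption: pinacol boronate 11 is taken as a catalogue compound.

Step 1
Reactants: 1 methyl α-D-galactopyranoside
Product: 2 methyl 6-deoxy-6-iodo-α-D-galactopyranoside
Conditions: PPh3, I2, imidazole, THF, reflux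
Reagents that add atoms: iodine, II
Why: Garegg–Samuelsson (Appel-type) iodination, in which the primary C6 hydroxyl forms the alkoxyphosphonium ion fastest and is displaced by iodide while the secondary hydroxyls and all stereocentres stay untouched.

Step 2
Reactants: 2 methyl 6-deoxy-6-iodo-α-D-galactopyranoside
Product: 3 methyl 6-deoxy-6-iodo-3,4-O-isopropylidene-α-D-galactopyranoside
Conditions: 2,2-dimethoxypropane, camphorsulfonic acid (cat.), acetone, rt
Reagents that add atoms: 2,2-dimethoxypropane, COC(C)(C)OC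
Why: Acid-catalysed acetal exchange (isopropylidenation), in which only the cis-3,4-diol (axial O4, equatorial O3) closes an unstrained dioxolane, so that O2–H stays free.

Step 3
Reactants: 3 methyl 6-deoxy-6-iodo-3,4-O-isopropylidene-α-D-galactopyranoside
Product: 5 methyl 6-deoxy-3,4-O-isopropylidene-2-O-methyl-β-L-arabino-hex-5-enopyranoside, via 2-O-methyl 6-iodide 4 (not isolated)
Conditions: NaH (excess), MeI, DMF, 0 °C to rt
Reagents that add atoms: iodomethane, CI
Why: Williamson methylation of the only free hydroxyl followed in the same flask by NaH-induced E2 dehydroiodination across C5–C6, a known one-pot etherification/elimination of 6-iodo glycosides that deliberately erases the C5 stereocentre and gives the exocyclic enol ether.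

Step 4
Reactants: 5 methyl 6-deoxy-3,4-O-isopropylidene-2-O-methyl-β-L-arabino-hex-5-enopyranoside
Product: 7 (3S,4S,5R,6R)-3-hydroxy-5,6-(isopropylidenedioxy)-4-methoxycyclohexan-1-one (3-OH cis to 4-OMe, trans to the dioxolane oxygens), via open-chain mercurio keto aldehyde 6 (not isolated)
Conditions: Hg(OCOCF3)2 (5–10 mol %), acetone/H2O (2:1), 0 °C to rt
Reagents that add atoms: water, O
Why: Ferrier carbocyclization: divalent mercury adds to the polarized exocyclic enol ether of 5 (Hg to the terminal CH2, water to the acetal-type carbon), the resulting hemiketal collapses with loss of methanol to the open-chain keto aldehyde 6 carrying a C–Hg bond α to the ketone, and this mercury enolate adds to the aldehyde in an intramolecular aldol that forms the ring C2–C3 bond and releases the catalyst. The closest known reaction type is the mercury-catalysed conversion of 6-deoxyhex-5-enopyranosides into 2-deoxyinososes. The six-membered carbocycle closes in a 6-(enolendo)-exo-trig mode. The new stereocentre C3 is set by the substrate: following the empirical rule of this reaction, the chair-like transition state places the new hydroxyl trans to the C5 oxygen (former sugar O3) and hence cis to the C4 methoxy group, as the target requires. Because the anomeric centre is erased before the bond forms, either anomer of 5 should converge on 7. The step needs facial selectivity at the aldehyde and survival of the dioxolane and of the elimination-prone β-hydroxy ketone, which the nearly neutral, catalytic conditions at room temperature should secure.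

Step 5
Reactants: 7 (3S,4S,5R,6R)-3-hydroxy-5,6-(isopropylidenedioxy)-4-methoxycyclohexan-1-one
Product: 8 (3S,4R,5R,6R)-3-(tert-butyldimethylsilyloxy)-5,6-(isopropylidenedioxy)-4-methoxycyclohexan-1-one
Conditions: TBSOTf, 2,6-lutidine, CH2Cl2, −78 °C
Reagents that add atoms: tert-butyldimethylsilyl trifluoromethanesulfonate, CC(C)(C)[Si](C)(C)OS(=O)(=O)C(F)(F)F
Why: Silyl triflate silylation with a hindered, weak pyridine base at low temperature should cap the C3 hydroxyl without β-elimination of the ketol or cleavage of the dioxolane.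

Step 6
Reactants: 8 (3S,4R,5R,6R)-3-(tert-butyldimethylsilyloxy)-5,6-(isopropylidenedioxy)-4-methoxycyclohexan-1-one
Product: 10 (3S,4R,5R,6R)-3-(tert-butyldimethylsilyloxy)-5,6-(isopropylidenedioxy)-4-methoxycyclohex-1-en-1-yl trifluoromethanesulfonate, via lithium enolate 9 (not isolated)
Conditions: LiN(SiMe3)2, THF, −78 °C; then Comins' reagent, −78 °C
Reagents that add atoms: Comins' reagent, N-(5-chloropyridin-2-yl)-1,1,1-trifluoro-N-(trifluoromethylsulfonyl)methanesulfonamide, O=S(=O)(N(c1ccc(Cl)cn1)S(=O)(=O)C(F)(F)F)C(F)(F)F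
Why: Enol triflate formation: the hindered amide should deprotonate the C2 methylene kinetically, not the alkoxy-bearing C6 methine locked in the dioxolane, the lithium enolate of a β-silyloxy ketone is stable to β-elimination at −78 °C, and O-sulfonylation at that temperature fixes the C1=C2 double bond.

Step 7
Reactants: 11 (E)-2-methyl-4-(4,4,5,5-tetramethyl-1,3,2-dioxaborolan-2-yl)but-3-en-2-ol; 12 2,3-dibromopropene (excess)
Product: 13 (E)-6-bromo-2-methylhepta-3,6-dien-2-ol
Conditions: Pd(PPh3)4 (cat.), K2CO3, THF/H2O, 50 °C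
Reagents that add atoms: none
Why: Suzuki–Miyaura allyl–alkenyl coupling, in which zerovalent palladium inserts into the allylic C–Br bond much faster than into the vinylic one, the 2-bromoallyl unit has equivalent termini, and the E geometry of the boronate is retained.

Step 8
Reactants: 13 (E)-6-bromo-2-methylhepta-3,6-dien-2-ol; 14 (trimethylsilyl)acetylene
Product: 15 (E)-2-methyl-6-methylidene-8-(trimethylsilyl)oct-3-en-7-yn-2-ol
Conditions: PdCl2(PPh3)2 (cat.), CuI (cat.), Et3N, THF, 50 °C, sealed vessel
Reagents that add atoms: none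
Why: Sonogashira coupling of a 2-bromo-1-alkene with a silyl-capped alkyne, which tolerates the free tertiary alcohol and leaves the skipped diene in place.

Step 9
Reactants: 15 (E)-2-methyl-6-methylidene-8-(trimethylsilyl)oct-3-en-7-yn-2-ol
Product: 16 (E)-2-methyl-6-methylideneoct-3-en-7-yn-2-ol
Conditions: K2CO3 (cat.), MeOH, rt
Reagents that add atoms: none
Why: Base-catalysed methanolysis of the alkynyl C–Si bond, mild enough not to isomerize the 1,4-diene.

Step 10
Reactants: 10 (3S,4R,5R,6R)-3-(tert-butyldimethylsilyloxy)-5,6-(isopropylidenedioxy)-4-methoxycyclohex-1-en-1-yl trifluoromethanesulfonate; 16 (E)-2-methyl-6-methylideneoct-3-en-7-yn-2-ol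
Product: 17 (3S,4R,5S,6S)-3-(tert-butyldimethylsilyloxy)-1-[(5E)-7-hydroxy-7-methyl-3-methylideneoct-5-en-1-yn-1-yl]-5,6-(isopropylidenedioxy)-4-methoxycyclohex-1-ene
Conditions: Pd(PPh3)4 (cat.), CuI (cat.), Et3N, DMF, rt, degassed
Reagents that add atoms: none
Why: Sonogashira coupling of a cyclohexenyl triflate, which should proceed at room temperature with retention of the C1=C2 position and without touching any stereocentre.

Step 11
Reactants: 17 (3S,4R,5S,6S)-3-(tert-butyldimethylsilyloxy)-1-[(5E)-7-hydroxy-7-methyl-3-methylideneoct-5-en-1-yn-1-yl]-5,6-(isopropylidenedioxy)-4-methoxycyclohex-1-ene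
Product: 18 (3S,4S,5S,6S)-1-[(5E)-7-hydroxy-7-methyl-3-methylideneoct-5-en-1-yn-1-yl]-5,6-(isopropylidenedioxy)-4-methoxycyclohex-1-en-3-ol
Conditions: Bu4NF, AcOH, THF, 0 °C to rt
Reagents that add atoms: none
Why: Fluoride-induced cleavage of the Si–O bond under buffered conditions, to which the dioxolane, the dienyne and the tertiary alcohol are inert.

Step 12
Reactants: 18 (3S,4S,5S,6S)-1-[(5E)-7-hydroxy-7-methyl-3-methylideneoct-5-en-1-yn-1-yl]-5,6-(isopropylidenedioxy)-4-methoxycyclohex-1-en-3-ol
Product: 19 (3S,4S,5S,6S)-1-[(5E)-7-hydroxy-7-methyl-3-methylideneoct-5-en-1-yn-1-yl]-5,6-(isopropylidenedioxy)-4-methoxycyclohex-1-en-3-yl acetate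
Conditions: Ac2O, pyridine, rt
Reagents that add atoms: acetic anhydride, CC(=O)OC(C)=O
Why: Pyridine-mediated acetylation should esterify the secondary allylic C3 hydroxyl, while the tertiary side-chain alcohol, which needs a nucleophilic catalyst or forcing conditions, stays free.

Step 13
Reactants: 19 (3S,4S,5S,6S)-1-[(5E)-7-hydroxy-7-methyl-3-methylideneoct-5-en-1-yn-1-yl]-5,6-(isopropylidenedioxy)-4-methoxycyclohex-1-en-3-yl acetate
Product: 20 (1S,4S,5S,6R)-4,5-dihydroxy-3-[(5E)-7-hydroxy-7-methyl-3-methylideneoct-5-en-1-yn-1-yl]-6-methoxycyclohex-2-en-1-yl acetate (3S,4R,5S,6S in the ring numbering used here)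
Conditions: AcOH/H2O (4:1), 40 °C
Reagents that add atoms: none
Why: Acid-catalysed hydrolysis of the isopropylidene acetal under mild conditions, in which the acetate cannot migrate because O4 is methylated and O5 lies trans to O3.

Compound list
1 | methyl α-D-galactopyranoside | CO[C@H]1O[C@H](CO)[C@H](O)[C@H](O)[C@H]1O | starting material
2 | methyl 6-deoxy-6-iodo-α-D-galactopyranoside | CO[C@H]1O[C@H](CI)[C@H](O)[C@H](O)[C@H]1O | intermediate
3 | methyl 6-deoxy-6-iodo-3,4-O-isopropylidene-α-D-galactopyranoside | CO[C@H]1O[C@H](CI)[C@@H]2OC(C)(C)O[C@@H]2[C@H]1O | intermediate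
4 | methyl 6-deoxy-6-iodo-3,4-O-isopropylidene-2-O-methyl-α-D-galactopyranoside (not isolated) | CO[C@H]1O[C@H](CI)[C@@H]2OC(C)(C)O[C@@H]2[C@H]1OC | intermediate
5 | methyl 6-deoxy-3,4-O-isopropylidene-2-O-methyl-β-L-arabino-hex-5-enopyranoside | CO[C@H]1OC(=C)[C@@H]2OC(C)(C)O[C@@H]2[C@H]1OC | intermediate
6 | 6-deoxy-3,4-O-isopropylidene-2-O-methyl-6-(trifluoroacetoxymercurio)-L-arabino-hexos-5-ulose, open-chain keto aldehyde (not isolated) | O=C[C@H](OC)[C@H]1OC(C)(C)O[C@H]1C(=O)C[Hg]OC(=O)C(F)(F)F | intermediate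
7 | (3S,4S,5R,6R)-3-hydroxy-5,6-(isopropylidenedioxy)-4-methoxycyclohexan-1-one | O=C1C[C@H](O)[C@H](OC)[C@H]2OC(C)(C)O[C@@H]12 | intermediate
8 | (3S,4R,5R,6R)-3-(tert-butyldimethylsilyloxy)-5,6-(isopropylidenedioxy)-4-methoxycyclohexan-1-one | O=C1C[C@H](O[Si](C)(C)C(C)(C)C)[C@H](OC)[C@H]2OC(C)(C)O[C@@H]12 | intermediate
9 | lithium enolate of 8 (C1–O, C1=C2; not isolated) | [Li+].[O-]C1=C[C@H](O[Si](C)(C)C(C)(C)C)[C@H](OC)[C@H]2OC(C)(C)O[C@@H]12 | intermediate
10 | (3S,4R,5R,6R)-3-(tert-butyldimethylsilyloxy)-5,6-(isopropylidenedioxy)-4-methoxycyclohex-1-en-1-yl trifluoromethanesulfonate | O=S(=O)(OC1=C[C@H](O[Si](C)(C)C(C)(C)C)[C@H](OC)[C@H]2OC(C)(C)O[C@@H]12)C(F)(F)F | intermediate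
11 | (E)-2-methyl-4-(4,4,5,5-tetramethyl-1,3,2-dioxaborolan-2-yl)but-3-en-2-ol | CC(C)(O)/C=C/B1OC(C)(C)C(C)(C)O1 | starting material
12 | 2,3-dibromopropene | C=C(Br)CBr | starting material
13 | (E)-6-bromo-2-methylhepta-3,6-dien-2-ol | C=C(Br)C/C=C/C(C)(C)O | intermediate
14 | (trimethylsilyl)acetylene | C#C[Si](C)(C)C | starting material
15 | (E)-2-methyl-6-methylidene-8-(trimethylsilyl)oct-3-en-7-yn-2-ol | C=C(C#C[Si](C)(C)C)C/C=C/C(C)(C)O | intermediate
16 | (E)-2-methyl-6-methylideneoct-3-en-7-yn-2-ol | C=C(C#C)C/C=C/C(C)(C)O | intermediate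
17 | (3S,4R,5S,6S)-3-(tert-butyldimethylsilyloxy)-1-[(5E)-7-hydroxy-7-methyl-3-methylideneoct-5-en-1-yn-1-yl]-5,6-(isopropylidenedioxy)-4-methoxycyclohex-1-ene | C=C(C#CC1=C[C@H](O[Si](C)(C)C(C)(C)C)[C@H](OC)[C@H]2OC(C)(C)O[C@@H]12)C/C=C/C(C)(C)O | intermediate
18 | (3S,4S,5S,6S)-1-[(5E)-7-hydroxy-7-methyl-3-methylideneoct-5-en-1-yn-1-yl]-5,6-(isopropylidenedioxy)-4-methoxycyclohex-1-en-3-ol | C=C(C#CC1=C[C@H](O)[C@H](OC)[C@H]2OC(C)(C)O[C@@H]12)C/C=C/C(C)(C)O | intermediate
19 | (3S,4S,5S,6S)-1-[(5E)-7-hydroxy-7-methyl-3-methylideneoct-5-en-1-yn-1-yl]-5,6-(isopropylidenedioxy)-4-methoxycyclohex-1-en-3-yl acetate | C=C(C#CC1=C[C@H](OC(C)=O)[C@H](OC)[C@H]2OC(C)(C)O[C@@H]12)C/C=C/C(C)(C)O | intermediate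
20 | (1S,4S,5S,6R)-4,5-dihydroxy-3-[(5E)-7-hydroxy-7-methyl-3-methylideneoct-5-en-1-yn-1-yl]-6-methoxycyclohex-2-en-1-yl acetate | C=C(C#CC1=C[C@H](OC(C)=O)[C@H](OC)[C@@H](O)[C@H]1O)C/C=C/C(C)(C)O | target

Total step count: 13 (ten on the main line, three for the side-chain fragment 16).
Longest linear sequence: 10 steps (steps 1–6 and 10–13, from 1 to 20).

Steps most likely to fail

Step 4 (key step). What may go wrong is poor facial selectivity in the intramolecular aldol, so that the C3 hydroxyl emerges mainly trans to the C4 methoxy group. The fallback sets C3 by SN2 inversion at the end instead of by the ring closure. It sets out from 5: the same cyclization gives the C3-epimeric ketol F1, which is silylated as in step 5 to the silyl ether F2 and converted through its lithium enolate F3 into the enol triflate F4. Coupling with 16 as in step 10 gives the dienyne F5, and desilylation as in step 11 gives the allylic alcohol F6. A Mitsunobu reaction of F6 with acetic acid (PPh3, diisopropyl azodicarboxylate, AcOH, THF, 0 °C) should install the acetate with inversion at C3; the fallback comes back to the route at 19.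

Step 6. What may go wrong is enolization toward C6, or β-elimination of the silyloxy group from the C2 enolate before it is trapped. The fallback makes the C1=C2 bond by alkynylation and dehydration instead of enolate chemistry. It sets out from 8: addition of HC≡CMgBr (THF, −78 to 0 °C), expected from the face opposite the dioxolane, gives the tertiary propargylic alcohol F7. Syn-dehydration with Burgess reagent (toluene, 50 °C) should remove the C1 hydroxyl together with a C2 hydrogen, since the C6 hydrogen lies anti to the hydroxyl in this adduct, and give the terminal enyne F8. Sonogashira coupling of F8 with vinyl bromide 13 (PdCl2(PPh3)2, CuI, Et3N, THF, 50 °C) comes back to the route at 17.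

Step 13. What may go wrong is acid-promoted ionization or hydrolysis of the allylic C3 acetate while the dioxolane is being cleaved. The fallback removes the acetal before the ester is introduced and masks the cis-diol only transiently. It sets out from 18: AcOH/H2O (4:1, 40 °C) gives the tetraol F9, and PhB(OH)2 (toluene, molecular sieves, rt) ties the cis C5/C6 diol into the cyclic phenylboronate F10. Ac2O/pyridine then acetylates the remaining secondary hydroxyl to give the acetate boronate F11. Exchange of boron with pinacol under neutral conditions (CH2Cl2, rt) comes back to the route at 20.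

Further compounds
F1 | step 4 | (3R,4S,5R,6R)-3-hydroxy-5,6-(isopropylidenedioxy)-4-methoxycyclohexan-1-one (C3 epimer of 7) | O=C1C[C@@H](O)[C@H](OC)[C@H]2OC(C)(C)O[C@@H]12
F2 | step 4 | C3 epimer of silyl ether 8 | O=C1C[C@@H](O[Si](C)(C)C(C)(C)C)[C@H](OC)[C@H]2OC(C)(C)O[C@@H]12
F3 | step 4 | lithium enolate of F2 (C3 epimer of 9) | [Li+].[O-]C1=C[C@@H](O[Si](C)(C)C(C)(C)C)[C@H](OC)[C@H]2OC(C)(C)O[C@@H]12
F4 | step 4 | C3 epimer of enol triflate 10 | O=S(=O)(OC1=C[C@@H](O[Si](C)(C)C(C)(C)C)[C@H](OC)[C@H]2OC(C)(C)O[C@@H]12)C(F)(F)F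
F5 | step 4 | C3 epimer of dienyne 17 | C=C(C#CC1=C[C@@H](O[Si](C)(C)C(C)(C)C)[C@H](OC)[C@H]2OC(C)(C)O[C@@H]12)C/C=C/C(C)(C)O
F6 | step 4 | C3 epimer of allylic alcohol 18 | C=C(C#CC1=C[C@@H](O)[C@H](OC)[C@H]2OC(C)(C)O[C@@H]12)C/C=C/C(C)(C)O
F7 | step 6 | 3-(tert-butyldimethylsilyloxy)-1-ethynyl-5,6-(isopropylidenedioxy)-4-methoxycyclohexan-1-ol (C1 hydroxyl cis to the dioxolane) | C#C[C@]1(O)C[C@H](O[Si](C)(C)C(C)(C)C)[C@H](OC)[C@H]2OC(C)(C)O[C@@H]12
F8 | step 6 | 3-(tert-butyldimethylsilyloxy)-1-ethynyl-5,6-(isopropylidenedioxy)-4-methoxycyclohex-1-ene | C#CC1=C[C@H](O[Si](C)(C)C(C)(C)C)[C@H](OC)[C@H]2OC(C)(C)O[C@@H]12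
F9 | step 13 | 1-[(5E)-7-hydroxy-7-methyl-3-methylideneoct-5-en-1-yn-1-yl]-4-methoxycyclohex-1-ene-3,5,6-triol (deacetyl target) | C=C(C#CC1=C[C@H](O)[C@H](OC)[C@@H](O)[C@H]1O)C/C=C/C(C)(C)O
F10 | step 13 | 5,6-O-phenylboronate of F9 | C=C(C#CC1=C[C@H](O)[C@H](OC)[C@H]2OB(c3ccccc3)O[C@@H]12)C/C=C/C(C)(C)O
F11 | step 13 | 3-O-acetyl 5,6-O-phenylboronate (boronate of 20) | C=C(C#CC1=C[C@H](OC(C)=O)[C@H](OC)[C@H]2OB(c3ccccc3)O[C@@H]12)C/C=C/C(C)(C)O
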